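Substrate goes to target and to intermediate B by steps first order in substrate, at 0.20 s⁻¹ and 0.070 s⁻¹, so the two are born in a fixed ratio that reagent does not enter, with target ahead.

    substrate + reagent → intermediate A (k1 = 26 M⁻¹ s⁻¹)
    substrate → target (k2 = 0.20 s⁻¹)
    substrate ⇌ intermediate B (K3 = 20, k3 = 0.070 s⁻¹)
    reagent + intermediate A → intermediate C (k4 = 0.18 M⁻¹ s⁻¹)
    intermediate B → side product A (k5 = 0.0025 s⁻¹)
    intermediate C → side product B (k6 = 0.015 s⁻¹)
    capture agent + intermediate C → trapped intermediate (k7 = 0.42 M⁻¹ s⁻¹)

all flasks: substrate 0.0050 M; capture agent 0.100 mM; time 40 s

| run | reagent |
|---|---|
| noon | 0.600 mM |
| spring | 2.00 mM |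
| dusk | 5.00 mM |
| summer | 15.0 mM |
| midnight | 50.0 mM |

- share of target in all that became target or side product A or side product B or trapped intermediate for noon, spring, dusk, summer, midnight, in this order
- the shape of the row from first to last (rises, then falls / falls all the way / hardly changes / rises all the way / falls, then rises)

- a step back or a flat step of under half a point counts as no turn
- "hardly changes" means that all values lie within two and a half points (for a concentration: within two and a half percent of the largest)
- run time (noon): 40 s

Let a be side product A per target and b side product B per target; the share of target (the selectivity) is then one over (one plus a plus b). Capture of intermediate C runs at 4.20 × 10⁻⁵ s⁻¹, far slower than its loss at 0.015 s⁻¹, so the trapped intermediate stays out of the reckoning.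

At the low end, intermediate B leaks at 0.0025 s⁻¹, which gives a = 0.0350 at 40 s, and with b set to zero the share is 96.6%.

At the high end, side product B has no rate at the start and must wait for two intermediates. For a reagent charge R, intermediate A is born at 26 M⁻¹ s⁻¹ times R against 0.20 s⁻¹ for target. Held at their starting rates, the two further steps then give 0.5 times their rate constants times t squared, with t the run time and R entering again through the second reagent step. This raw leak equals the square of R/Rc. The crossover charge Rc, the reagent charge that makes the raw leak equal to one, is 59.7 mM.

At midnight the raw leak is 0.702, and the following factors slow it. Substrate leaves at 1.57 s⁻¹ in all, which takes 0.637 s off the clock, a factor 0.968. The first reagent step leaves reagent at 45.9 mM, a factor 0.917. Intermediates A and C drain as they feed onward, a factor of about 0.733. Together these give b = 0.457 at midnight, and a share of 67.0%. Since the raw leak grows with the square of R, larger at midnight than in summer, the row should fall all the way, slowly at first.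

The forecast gives 97.3%, 97.2%, 97%, 94%, 68.5%, falls all the way, holding that “Only at high reagent does the route through intermediates A and C feed side product B appreciably”.

The simulation gives 97.2%, 97.2%, 96.9%, 94.0%, 68.0%: the row falls all the way.

At midnight, the rate into intermediate A starts 6.50 times the rate into target, and at 40.0 s the flask holds 13.3% target, 60.0% intermediate A and 5.82% side product B, a reading of 0.438 side product B per target against the 0.457 reckoned. Summer, charged below Rc, has a raw leak of 0.0632; the same factors, reckoned for its charge, bring it to 0.0374 and a share of 93.3%, while that flask reads 0.0342 per target and a share of 94.0%.

All constants were set for the occasion; the run is a simulation.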